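**Retrosynthetic overview**

1. The last C–C bond is C2 (ring C of the flavanone)–C1′ (ring B). It is made by a catalyst-controlled asymmetric 1,4-addition of a ring-B arylboronic acid, which already carries the complete cyclohexene, to the flat, achiral 7-silyloxychromone; this sets 2R as the fourth stereocentre, independently of the other three.
2. Enabling feature: C2 is the β-carbon of the vinylogous ester O1–C2=C3–C4=O of ring C, so the C2–C1′ bond is the one a conjugate arylation of a chromone creates. C1′ lies para to O4′ and ortho to O2′, which is C5 of 2,4-dihydroxybenzaldehyde, where a bromine (then boron) is available and marks ring B alone among three resorcinol rings.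
3. The cyclohexene ring comes from an enantioselective exo Diels–Alder reaction of a borate-chelated 2′-hydroxychalcone with an (E)-1-aryl-3-methylbuta-1,3-diene that already bears the boronate; it sets the all-trans triad 3″R,4″R,5″S.
4. The chalcone comes from a Claisen–Schmidt condensation; the diene from Miyaura borylation and two Wittig olefinations of 5-bromo-2,4-dihydroxybenzaldehyde.
5. Ring order: all benzene rings and the pyranone ring are bought; the cyclohexene ring is closed in step 10; ring C goes from chromone to chromanone in step 14. All phenols travel as silyl ethers and are freed last by buffered fluoride, because C2 of a 2′,4′-dihydroxyflavanone is labile to acid and base.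

Key step: step 14

Abbreviations: TBS = tert-butyldimethylsilyl (TBSO = its ether oxygen); MOM = methoxymethyl; Bpin = 4,4,5,5-tetramethyl-1,3,2-dioxaborolan-2-yl; VANOL = 3,3′-diphenyl-2,2′-binaphthalene-1,1′-diol; (S)-t-BuPyOX = (S)-4-tert-butyl-2-(pyridin-2-yl)-4,5-dihydrooxazole.

Locants: flavanone numbering O1, C2, C3, C4 with ring B C1′–C6′. Cyclohexene: C1″ (C–CH3), C2″ (=CH), C3″ (bonded to ring B), C4″ (aroyl), C5″ (aryl), C6″ (CH2). In the systematic names these are C3, C2, C1, C6, C5, C4 of the cyclohex-2-en-1-yl group, so 3″R,4″R,5″S equals 1R,6R,5S.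

Assumption: the absolute sense of induction of (S)-t-BuPyOX in step 14 is taken from the usual stereochemical models of this catalyst class; if a calibration run on the parent chromone shows the opposite sense, the antipodal ligand (both are commercial) is used without other change. Both VANOL enantiomers are also commercial, and the one that gives the drawn configuration in step 10 is chosen by a calibration run on the parent chalcone.

**Route**

Step 1
Reactants: 1 1-(2,4-dihydroxyphenyl)ethan-1-one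
Product: 2 1-[2-hydroxy-4-(methoxymethoxy)phenyl]ethan-1-one
Conditions: MOMCl (1.1 equiv), K2CO3, acetone, 0 °C to rt
Reagents that add atoms: chloromethyl methyl ether, COCCl
Why: Williamson-type O-alkylation that should stop at the 4-OH, because the 2-OH is held in a hydrogen bond to the ketone and is far less nucleophilic.

Step 2
Reactants: 3 2,4-dihydroxybenzaldehyde
Product: 4 2,4-bis(methoxymethoxy)benzaldehyde
Conditions: NaH, MOMCl (2.5 equiv), DMF, 0 °C to rt
Reagents that add atoms: chloromethyl methyl ether, COCCl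
Why: both phenoxides, formed irreversibly with NaH, are alkylated (Williamson ether synthesis), which removes the acidic protons that would stall the aldol step.

Step 3
Reactants: 2 1-[2-hydroxy-4-(methoxymethoxy)phenyl]ethan-1-one; 4 2,4-bis(methoxymethoxy)benzaldehyde
Product: 5 (E)-3-[2,4-bis(methoxymethoxy)phenyl]-1-[2-hydroxy-4-(methoxymethoxy)phenyl]prop-2-en-1-one
Conditions: KOH, EtOH/H2O, rt
Reagents that add atoms: none
Why: Claisen–Schmidt condensation in which the enolate of 2 adds to the non-enolisable aldehyde 4 and loss of water gives the conjugated enone in its thermodynamically favoured E geometry.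

Step 4
Reactants: 5 (E)-3-[2,4-bis(methoxymethoxy)phenyl]-1-[2-hydroxy-4-(methoxymethoxy)phenyl]prop-2-en-1-one
Product: 6 (E)-1,3-bis(2,4-dihydroxyphenyl)prop-2-en-1-one
Conditions: HCl (3 M aq), MeOH, 50 °C
Reagents that add atoms: none
Why: acid-catalysed transacetalisation of the three MOM ethers to methanol, run briefly so that the E-enone does not isomerise and cyclise through its ring-B 2-OH.

Step 5
Reactants: 6 (E)-1,3-bis(2,4-dihydroxyphenyl)prop-2-en-1-one
Product: 7 (E)-3-[2,4-bis(TBSO)phenyl]-1-[4-(TBSO)-2-hydroxyphenyl]prop-2-en-1-one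
Conditions: TBSCl (3.3 equiv), imidazole, DMF, 0 °C
Reagents that add atoms: tert-butyldimethylsilyl chloride, CC(C)(C)[Si](C)(C)Cl
Why: silylation of the three unchelated phenols, the 2′-OH being hydrogen-bonded to the carbonyl group and therefore the slowest to react, so that it stays free for boron binding in step 10.

Step 6
Reactants: 8 5-bromo-2,4-dihydroxybenzaldehyde
Product: 9 5-bromo-2,4-bis(TBSO)benzaldehyde
Conditions: TBSCl (2.5 equiv), imidazole, DMF, rt
Reagents that add atoms: tert-butyldimethylsilyl chloride, CC(C)(C)[Si](C)(C)Cl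
Why: imidazole-promoted silylation of both phenols gives a substrate free of acidic protons for the palladium and ylide steps.

Step 7
Reactants: 9 5-bromo-2,4-bis(TBSO)benzaldehyde
Product: 10 2,4-bis(TBSO)-5-Bpin-benzaldehyde
Conditions: B2pin2, PdCl2(dppf) (5 mol%), KOAc, 1,4-dioxane, 85 °C
Reagents that add atoms: bis(pinacolato)diboron, CC1(C)OB(OC1(C)C)B1OC(C)(C)C(C)(C)O1
Why: Miyaura borylation (oxidative addition of zerovalent palladium into C–Br, acetate-assisted transmetalation with the diboron, reductive elimination), in which the weak base KOAc spares the aldehyde and the aryl silyl ethers.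

Step 8
Reactants: 10 2,4-bis(TBSO)-5-Bpin-benzaldehyde
Product: 11 (E)-4-[2,4-bis(TBSO)-5-Bpin-phenyl]but-3-en-2-one
Conditions: Ph3P=CHC(O)CH3, toluene, 100 °C
Reagents that add atoms: 1-(triphenyl-λ5-phosphanylidene)propan-2-one, CC(=O)C=P(c1ccccc1)(c1ccccc1)c1ccccc1
Why: Wittig reaction with a stabilised ylide, which is E-selective and neutral, so the silyl ethers and the boronate are untouched.

Step 9
Reactants: 11 (E)-4-[2,4-bis(TBSO)-5-Bpin-phenyl]but-3-en-2-one
Product: 12 (E)-1-[2,4-bis(TBSO)-5-Bpin-phenyl]-3-methylbuta-1,3-diene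
Conditions: Ph3PCH3Br, NaN(SiMe3)2, THF, −78 to 0 °C
Reagents that add atoms: methyltriphenylphosphonium bromide, C[P+](c1ccccc1)(c1ccccc1)c1ccccc1.[Br-] (delivers CH2 through its ylide C=P(c1ccccc1)(c1ccccc1)c1ccccc1)
Why: Wittig methylenation of the methyl ketone at low temperature, which leaves the existing E-alkene and the pinacol boronate intact and gives the s-cis-accessible diene.

Step 10
Reactants: 7 (E)-3-[2,4-bis(TBSO)phenyl]-1-[4-(TBSO)-2-hydroxyphenyl]prop-2-en-1-one; 12 (E)-1-[2,4-bis(TBSO)-5-Bpin-phenyl]-3-methylbuta-1,3-diene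
Product: 15 exo adduct 2-{5-[(1R,5S,6R)-6-[4-(TBSO)-2-hydroxybenzoyl]-5-[2,4-bis(TBSO)phenyl]-3-methylcyclohex-2-en-1-yl]-2,4-bis(TBSO)phenyl}-4,4,5,5-tetramethyl-1,3,2-dioxaborolane, via chalcone borate 13 (not isolated), via adduct borate 14 (not isolated)
Conditions: VANOL (1.2 equiv, the enantiomer that gives 3″R,4″R,5″S), BH3·THF (1.2 equiv), AcOH (1.2 equiv), THF, rt, then evaporation; 7, then 12 (1.5 equiv), PhCF3, rt; aqueous NaHCO3 work-up
Reagents that add atoms: none
Why: Diels–Alder reaction of the 2′-hydroxychalcone held as an O,O-chelated tetracoordinate borate, in which the E-enone fixes C4″/C5″ trans, the exo transition state (aroyl-borate unit turned away from the diene) gives C3″/C4″ trans, bonding of the unsubstituted diene terminus to the β-carbon sets the regiochemistry, and the VANOL backbone shields one enone face to give 3″R,4″R,5″S, the endo (3″S) isomer expected alongside being removed by chromatography.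

Step 11
Reactants: 15 exo adduct (free 2-hydroxybenzoyl group)
Product: 16 2-{5-[(1R,5S,6R)-6-[2,4-bis(TBSO)benzoyl]-5-[2,4-bis(TBSO)phenyl]-3-methylcyclohex-2-en-1-yl]-2,4-bis(TBSO)phenyl}-4,4,5,5-tetramethyl-1,3,2-dioxaborolane
Conditions: TBSOTf, 2,6-lutidine, CH2Cl2, −40 to 0 °C
Reagents that add atoms: tert-butyldimethylsilyl trifluoromethanesulfonate, CC(C)(C)[Si](C)(C)OS(=O)(=O)C(F)(F)F
Why: the silyl triflate overcomes the hydrogen bond of the chelated phenol, so that no 2-acylphenol (a bidentate O,O-ligand for palladium) remains for step 14, while the hindered methine α to the ketone disfavours silyl enol ether formation.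

Step 12
Reactants: 16 hexa-TBS pinacol boronate
Product: 17 {5-[(1R,5S,6R)-6-[2,4-bis(TBSO)benzoyl]-5-[2,4-bis(TBSO)phenyl]-3-methylcyclohex-2-en-1-yl]-2,4-bis(TBSO)phenyl}boronic acid
Conditions: NaIO4, NH4OAc, acetone/THF/H2O, rt
Reagents that add atoms: water, O
Why: the hydrolysis equilibrium of the pinacol ester is pulled to the boronic acid by periodate (Malaprade) cleavage of the released pinacol at buffered pH, conditions that leave aryl silyl ethers, ketone and alkene alone.

Step 13
Reactants: 18 7-hydroxy-4H-chromen-4-one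
Product: 19 7-(TBSO)-4H-chromen-4-one
Conditions: TBSCl, imidazole, DMF, rt
Reagents that add atoms: tert-butyldimethylsilyl chloride, CC(C)(C)[Si](C)(C)Cl
Why: silylation of the only phenol makes the chromone soluble in the chlorinated solvent of step 14 and gives it the same protecting group as the rest of the molecule.

Step 14
Reactants: 17 hexa-TBS arylboronic acid; 19 7-(TBSO)-4H-chromen-4-one (2 equiv)
Product: 20 (2R)-2-{5-[(1R,5S,6R)-6-[2,4-bis(TBSO)benzoyl]-5-[2,4-bis(TBSO)phenyl]-3-methylcyclohex-2-en-1-yl]-2,4-bis(TBSO)phenyl}-7-(TBSO)-2,3-dihydro-4H-chromen-4-one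
Conditions: Pd(OCOCF3)2 (10 mol%), (S)-t-BuPyOX (12 mol%), H2O (5 equiv), ClCH2CH2Cl, 50 °C
Reagents that add atoms: none
Why: Transmetalation of boronic acid 17 to the cationic PyOX complex of divalent palladium gives an arylpalladium species that inserts the C2=C3 bond of chromone 19 with aryl delivery to C2, and the resulting palladium enolate is protonated by water, so the metal stays divalent and no β-hydride elimination to the flavone occurs. The closest known reaction type is the palladium-catalysed asymmetric conjugate addition of arylboronic acids to chromones, which gives 2-arylchroman-4-ones. No ring is closed; ring C is already present in 19 and only changes from enone to ketone. The new stereocentre C2 is controlled by the tert-butyl group of the (S)-ligand, which lets the chromone present only one enantiotopic face of C2 to the migrating aryl group (2R expected), while the three cyclohexene stereocentres lie at least five bonds away and should exert no bias, so the outcome is catalyst controlled. The step needs 1,4- over 1,2-addition and chemoselectivity among two ketones and an alkene; only C2 of 19 is an unhindered conjugate acceptor, the C4″ aryl ketone is not conjugated to an alkene, and the trisubstituted cyclohexene is flanked by an aryl-bearing carbon and a methyl group. Site selectivity on the nucleophile is secured by the boron atom, which marks C1′ of ring B alone among the three resorcinol-type rings.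

Step 15
Reactants: 20 hepta-TBS flavanone
Product: 21 (2R)-2-{5-[(1R,5S,6R)-6-(2,4-dihydroxybenzoyl)-5-(2,4-dihydroxyphenyl)-3-methylcyclohex-2-en-1-yl]-2,4-dihydroxyphenyl}-7-hydroxy-2,3-dihydro-4H-chromen-4-one (target)
Conditions: Bu4NF, AcOH (1:1, excess), THF, 0 °C to rt
Reagents that add atoms: none
Why: fluoride cleaves each aryl silyl ether at silicon while acetic acid protonates every phenoxide as it forms, so neither retro-oxa-Michael opening of ring C nor ionisation of the benzylic C2–O1 bond should scramble C2, and no other stereocentre is touched.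

**Compound list**

1 | 1-(2,4-dihydroxyphenyl)ethan-1-one | CC(=O)c1ccc(O)cc1O | starting material
2 | 1-[2-hydroxy-4-(methoxymethoxy)phenyl]ethan-1-one | CC(=O)c1ccc(OCOC)cc1O | intermediate
3 | 2,4-dihydroxybenzaldehyde | O=Cc1ccc(O)cc1O | starting material
4 | 2,4-bis(methoxymethoxy)benzaldehyde | COCOc1ccc(C=O)c(OCOC)c1 | intermediate
5 | (E)-3-[2,4-bis(methoxymethoxy)phenyl]-1-[2-hydroxy-4-(methoxymethoxy)phenyl]prop-2-en-1-one | COCOc1ccc(C(=O)/C=C/c2ccc(OCOC)cc2OCOC)c(O)c1 | intermediate
6 | (E)-1,3-bis(2,4-dihydroxyphenyl)prop-2-en-1-one | O=C(/C=C/c1ccc(O)cc1O)c1ccc(O)cc1O | intermediate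
7 | (E)-3-[2,4-bis(TBSO)phenyl]-1-[4-(TBSO)-2-hydroxyphenyl]prop-2-en-1-one | CC(C)(C)[Si](C)(C)Oc1ccc(C(=O)/C=C/c2ccc(O[Si](C)(C)C(C)(C)C)cc2O[Si](C)(C)C(C)(C)C)c(O)c1 | intermediate
8 | 5-bromo-2,4-dihydroxybenzaldehyde | O=Cc1cc(Br)c(O)cc1O | starting material
9 | 5-bromo-2,4-bis(TBSO)benzaldehyde | O=Cc1cc(Br)c(O[Si](C)(C)C(C)(C)C)cc1O[Si](C)(C)C(C)(C)C | intermediate
10 | 2,4-bis(TBSO)-5-Bpin-benzaldehyde | O=Cc1cc(B2OC(C)(C)C(C)(C)O2)c(O[Si](C)(C)C(C)(C)C)cc1O[Si](C)(C)C(C)(C)C | intermediate
11 | (E)-4-[2,4-bis(TBSO)-5-Bpin-phenyl]but-3-en-2-one | CC(=O)/C=C/c1cc(B2OC(C)(C)C(C)(C)O2)c(O[Si](C)(C)C(C)(C)C)cc1O[Si](C)(C)C(C)(C)C | intermediate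
12 | (E)-1-[2,4-bis(TBSO)-5-Bpin-phenyl]-3-methylbuta-1,3-diene | C=C(C)/C=C/c1cc(B2OC(C)(C)C(C)(C)O2)c(O[Si](C)(C)C(C)(C)C)cc1O[Si](C)(C)C(C)(C)C | intermediate
13 | chalcone borate: 7 bound through its 2′-phenolate oxygen and its carbonyl oxygen to the boron atom of the VANOL diolate (tetracoordinate borate; axial chirality not encoded in the SMILES) | CC(C)(C)[Si](C)(C)Oc1ccc2c(c1)O[B-]1(Oc3c(-c4c(O1)c5ccccc5cc4-c4ccccc4)c(-c4ccccc4)cc4ccccc34)[O+]=C2/C=C/c1ccc(O[Si](C)(C)C(C)(C)C)cc1O[Si](C)(C)C(C)(C)C | intermediate (not isolated)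
14 | adduct borate: the same O,O-chelate of exo adduct 15 on the VANOL borate (3″R,4″R,5″S) | CC1=C[C@@H](c2cc(B3OC(C)(C)C(C)(C)O3)c(O[Si](C)(C)C(C)(C)C)cc2O[Si](C)(C)C(C)(C)C)[C@H](C2=[O+][B-]3(Oc4c(-c5c(O3)c6ccccc6cc5-c5ccccc5)c(-c5ccccc5)cc5ccccc45)Oc3cc(O[Si](C)(C)C(C)(C)C)ccc23)[C@@H](c2ccc(O[Si](C)(C)C(C)(C)C)cc2O[Si](C)(C)C(C)(C)C)C1 | intermediate (not isolated)
15 | exo adduct 2-{5-[(1R,5S,6R)-6-[4-(TBSO)-2-hydroxybenzoyl]-5-[2,4-bis(TBSO)phenyl]-3-methylcyclohex-2-en-1-yl]-2,4-bis(TBSO)phenyl}-4,4,5,5-tetramethyl-1,3,2-dioxaborolane | CC1=C[C@@H](c2cc(B3OC(C)(C)C(C)(C)O3)c(O[Si](C)(C)C(C)(C)C)cc2O[Si](C)(C)C(C)(C)C)[C@H](C(=O)c2ccc(O[Si](C)(C)C(C)(C)C)cc2O)[C@@H](c2ccc(O[Si](C)(C)C(C)(C)C)cc2O[Si](C)(C)C(C)(C)C)C1 | intermediate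
16 | 2-{5-[(1R,5S,6R)-6-[2,4-bis(TBSO)benzoyl]-5-[2,4-bis(TBSO)phenyl]-3-methylcyclohex-2-en-1-yl]-2,4-bis(TBSO)phenyl}-4,4,5,5-tetramethyl-1,3,2-dioxaborolane | CC1=C[C@@H](c2cc(B3OC(C)(C)C(C)(C)O3)c(O[Si](C)(C)C(C)(C)C)cc2O[Si](C)(C)C(C)(C)C)[C@H](C(=O)c2ccc(O[Si](C)(C)C(C)(C)C)cc2O[Si](C)(C)C(C)(C)C)[C@@H](c2ccc(O[Si](C)(C)C(C)(C)C)cc2O[Si](C)(C)C(C)(C)C)C1 | intermediate
17 | {5-[(1R,5S,6R)-6-[2,4-bis(TBSO)benzoyl]-5-[2,4-bis(TBSO)phenyl]-3-methylcyclohex-2-en-1-yl]-2,4-bis(TBSO)phenyl}boronic acid | CC1=C[C@@H](c2cc(B(O)O)c(O[Si](C)(C)C(C)(C)C)cc2O[Si](C)(C)C(C)(C)C)[C@H](C(=O)c2ccc(O[Si](C)(C)C(C)(C)C)cc2O[Si](C)(C)C(C)(C)C)[C@@H](c2ccc(O[Si](C)(C)C(C)(C)C)cc2O[Si](C)(C)C(C)(C)C)C1 | intermediate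
18 | 7-hydroxy-4H-chromen-4-one | O=c1ccoc2cc(O)ccc12 | starting material
19 | 7-(TBSO)-4H-chromen-4-one | CC(C)(C)[Si](C)(C)Oc1ccc2c(=O)ccoc2c1 | intermediate
20 | (2R)-2-{5-[(1R,5S,6R)-6-[2,4-bis(TBSO)benzoyl]-5-[2,4-bis(TBSO)phenyl]-3-methylcyclohex-2-en-1-yl]-2,4-bis(TBSO)phenyl}-7-(TBSO)-2,3-dihydro-4H-chromen-4-one | CC1=C[C@@H](c2cc([C@H]3CC(=O)c4ccc(O[Si](C)(C)C(C)(C)C)cc4O3)c(O[Si](C)(C)C(C)(C)C)cc2O[Si](C)(C)C(C)(C)C)[C@H](C(=O)c2ccc(O[Si](C)(C)C(C)(C)C)cc2O[Si](C)(C)C(C)(C)C)[C@@H](c2ccc(O[Si](C)(C)C(C)(C)C)cc2O[Si](C)(C)C(C)(C)C)C1 | intermediate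
21 | (2R)-2-{5-[(1R,5S,6R)-6-(2,4-dihydroxybenzoyl)-5-(2,4-dihydroxyphenyl)-3-methylcyclohex-2-en-1-yl]-2,4-dihydroxyphenyl}-7-hydroxy-2,3-dihydro-4H-chromen-4-one | CC1=C[C@@H](c2cc([C@H]3CC(=O)c4ccc(O)cc4O3)c(O)cc2O)[C@H](C(=O)c2ccc(O)cc2O)[C@@H](c2ccc(O)cc2O)C1 | target

**Totals**

Total step count: 15.
Longest linear sequence: 9 steps (8 → 9 → 10 → 11 → 12 → 15 → 16 → 17 → 20 → 21, i.e. steps 6, 7, 8, 9, 10, 11, 12, 14, 15; the branches from 1 and from 3 are equally long).

**Steps most likely to fail**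

Step 14. What may go wrong: slow transmetalation and insertion of the ortho-silyloxy aryl group; protodeboronation of the electron-rich boronic acid, which here is the valuable partner and cannot be used in excess; and erosion of the catalyst-controlled facial selectivity at C2. Fallback: the two unions are made in the reverse order, so that the C2–C1′ bond is formed on a cheap boronic acid used in excess and the cyclohexene is closed last. The fallback sets out from 10. Cleavage of its pinacol ester (NaIO4, NH4OAc, acetone/H2O) should give 5-formyl-2,4-bis(TBSO)phenylboronic acid F1. Its addition (2.5 equiv) to 19 under the conditions of step 14 should give the aldehyde (2R)-2-[5-formyl-2,4-bis(TBSO)phenyl]-7-(TBSO)chroman-4-one F2, whose enantiomeric purity can be raised by recrystallisation at this simple stage. Allylboration of the aldehyde group alone with 2-methylallylboronic acid pinacol ester (toluene, 60 °C) should give the homoallylic alcohol F3 as a mixture of carbinol epimers, and elimination with the Burgess reagent (toluene, 50 °C) should give the E-diene F4. Cycloaddition of F4 with 7 under the conditions of step 10 (through chalcone borate 13) should give, via the adduct borate F5, which is not isolated, the exo adduct F6, which carries six TBS groups and a free chelated phenol. The desilylation of step 15 converts F6 into 21, where the fallback comes back to the route.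

Step 10. What may go wrong: poor exo/endo selectivity, low facial selectivity with the bulky ortho-silyloxy diene, and polymerisation of the diene before it is consumed. Fallback: asymmetric induction is given up for resolution. The fallback sets out from 7 and 12. Their thermal cycloaddition without any promoter (toluene, 150 °C, sealed tube, radical inhibitor) should give, after removal of the endo isomers on silica, the racemic exo adduct, that is 15 together with its enantiomer F7. The two are separated by preparative chromatography on a chiral stationary phase, and 15 re-enters the route at step 11.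

Step 12. What may go wrong: incomplete cleavage of the hindered pinacol ester, and protodeboronation or anhydride formation of the electron-rich boronic acid during oxidative work-up and chromatography. Fallback: boron is transferred instead of the diol being destroyed. The fallback sets out from 16. Stirring with diethanolamine (Et2O/i-PrOH, rt) should move boron from pinacol onto the aminodiol and precipitate the tetracoordinate diethanolamine adduct F8, which is purified by filtration. Brief partition of F8 between ether and dilute aqueous acid (pH 4–5) should release boronic acid 17 into the organic phase, where the fallback comes back to the route without an oxidant or chromatography.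

**Further compounds**

F1 | step 14 | 5-formyl-2,4-bis(TBSO)phenylboronic acid | O=Cc1cc(B(O)O)c(O[Si](C)(C)C(C)(C)C)cc1O[Si](C)(C)C(C)(C)C
F2 | step 14 | (2R)-2-[5-formyl-2,4-bis(TBSO)phenyl]-7-(TBSO)-2,3-dihydro-4H-chromen-4-one | O=Cc1cc([C@H]2CC(=O)c3ccc(O[Si](C)(C)C(C)(C)C)cc3O2)c(O[Si](C)(C)C(C)(C)C)cc1O[Si](C)(C)C(C)(C)C
F3 | step 14 | (2R)-2-[5-(1-hydroxy-3-methylbut-3-en-1-yl)-2,4-bis(TBSO)phenyl]-7-(TBSO)-2,3-dihydro-4H-chromen-4-one (carbinol epimers) | C=C(C)CC(O)c1cc([C@H]2CC(=O)c3ccc(O[Si](C)(C)C(C)(C)C)cc3O2)c(O[Si](C)(C)C(C)(C)C)cc1O[Si](C)(C)C(C)(C)C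
F4 | step 14 | (2R)-2-{5-[(E)-3-methylbuta-1,3-dien-1-yl]-2,4-bis(TBSO)phenyl}-7-(TBSO)-2,3-dihydro-4H-chromen-4-one | C=C(C)/C=C/c1cc([C@H]2CC(=O)c3ccc(O[Si](C)(C)C(C)(C)C)cc3O2)c(O[Si](C)(C)C(C)(C)C)cc1O[Si](C)(C)C(C)(C)C
F5 | step 14 | adduct borate of F6: O,O-chelate of its 2-hydroxybenzoyl group on the VANOL borate (not isolated) | CC1=C[C@@H](c2cc([C@H]3CC(=O)c4ccc(O[Si](C)(C)C(C)(C)C)cc4O3)c(O[Si](C)(C)C(C)(C)C)cc2O[Si](C)(C)C(C)(C)C)[C@H](C2=[O+][B-]3(Oc4c(-c5c(O3)c6ccccc6cc5-c5ccccc5)c(-c5ccccc5)cc5ccccc45)Oc3cc(O[Si](C)(C)C(C)(C)C)ccc23)[C@@H](c2ccc(O[Si](C)(C)C(C)(C)C)cc2O[Si](C)(C)C(C)(C)C)C1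
F6 | step 14 | (2R)-2-{5-[(1R,5S,6R)-6-[4-(TBSO)-2-hydroxybenzoyl]-5-[2,4-bis(TBSO)phenyl]-3-methylcyclohex-2-en-1-yl]-2,4-bis(TBSO)phenyl}-7-(TBSO)-2,3-dihydro-4H-chromen-4-one | CC1=C[C@@H](c2cc([C@H]3CC(=O)c4ccc(O[Si](C)(C)C(C)(C)C)cc4O3)c(O[Si](C)(C)C(C)(C)C)cc2O[Si](C)(C)C(C)(C)C)[C@H](C(=O)c2ccc(O[Si](C)(C)C(C)(C)C)cc2O)[C@@H](c2ccc(O[Si](C)(C)C(C)(C)C)cc2O[Si](C)(C)C(C)(C)C)C1
F7 | step 10 | enantiomer of 15, the (1S,5R,6S) exo adduct | CC1=C[C@H](c2cc(B3OC(C)(C)C(C)(C)O3)c(O[Si](C)(C)C(C)(C)C)cc2O[Si](C)(C)C(C)(C)C)[C@@H](C(=O)c2ccc(O[Si](C)(C)C(C)(C)C)cc2O)[C@H](c2ccc(O[Si](C)(C)C(C)(C)C)cc2O[Si](C)(C)C(C)(C)C)C1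
F8 | step 12 | diethanolamine adduct of boronic acid 17 (tetracoordinate N→B 1,3,6,2-dioxazaborocane) | CC1=C[C@@H](c2cc([B-]34OCC[NH+]3CCO4)c(O[Si](C)(C)C(C)(C)C)cc2O[Si](C)(C)C(C)(C)C)[C@H](C(=O)c2ccc(O[Si](C)(C)C(C)(C)C)cc2O[Si](C)(C)C(C)(C)C)[C@@H](c2ccc(O[Si](C)(C)C(C)(C)C)cc2O[Si](C)(C)C(C)(C)C)C1
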